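A fraction of the pair charged, left-handed and right-handed substrate together, is my unit, and in it the reagent, the limiting reagent, has room for 40.0% of product in east, epsilon and gamma alike.

common to all: left-handed substrate 0.050 M; right-handed substrate 0.050 M

| flask | reagent | free catalyst | remark | time |
|---|---|---|---|---|
| east | 0.040 M | 1.5 mM | run made earlier |  |
| epsilon | 0.0400 M | 1.0 mM |  | 2.5 d |
| gamma | 0.0400 M | 1.0 mM |  | 0.60 d |

east run (percent of the left-handed substrate and right-handed substrate together charged)

| time / h | right-handed substrate / % | left-handed substrate / % | left-handed product / % |
|---|---|---|---|
| 0.333 | 49.7 | 47.8 | 1.7 |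
| 1.00 | 49.8 | 44.1 | 4.8 |
| 1.50 | 49.4 | 42.2 | 7.9 |
| 2.50 | 49.9 | 38.1 | 10.3 |
| 4.00 | 48.8 | 33.3 | 14.5 |
| 5.00 | 47.9 | 31.3 | 17.1 |
| 6.00 | 47.8 | 29.1 | 20.3 |

(standard deviation of a reading: 0.5 percentage points)

- free catalyst is single-handed; left-handed substrate and right-handed substrate are mirror images of each other, charged as a racemate, each of them at the stated concentration
- what was read earlier has a scatter of 0.5 percentage points, one standard deviation
- an excess is the difference of the two amounts in percent of their sum
- an excess is below zero if the other one leads
- no earlier run changes the charge of free catalyst; that part of a forecast is a guess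

1. the winner by excess of right-handed substrate over left-handed substrate among what is left of the two; "neither" if no more than 2 percentage points parts them (epsilon / gamma / neither)
2. excess of right-handed substrate over left-handed substrate among what is left of the two at the end, epsilon
3. excess of right-handed substrate over left-handed substrate among what is left of the two at the end, gamma

I count one reagent used per left-handed product. East then gives 5.82 h from the reading at 2.50 h and 5.87 h from the reading at 6.00 h for the reagent half-life, the time in which the unused reagent falls to half. If it goes inversely with free catalyst, which is a guess, it becomes 8.81 h at the charge of epsilon and gamma. So I reckon that 0.890% of the reagent stays in epsilon and 32.2% in gamma.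

For the bound from above, suppose nothing leaks and every product comes from left-handed substrate: the excess is 65.7% for epsilon and 37.2% for gamma. For the bound from below, I charge the 2.2 percentage points that right-handed substrate lost in east to a leak into left-handed substrate, across half the last gap. That reads as a relaxation half-life of 8.84 h, close to the reagent's reckoned one in epsilon and gamma, and gives 2.78% for epsilon and 20.0% for gamma.

But a leak keeps the sum of the three east columns, and at 6.00 h that sum reads 97.2%, so I take it that something unseen shares the loss. As a guess, I commit to a leak half as fast as that. The gap between the two substrates then peaks at 0.734 d, the crossing where the reagent's feed equals the leak's drain. Gamma stops before it and epsilon well after, which gives 11.3% for epsilon and 26.9% for gamma, so I name gamma.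

The forecast names epsilon, unlike me, with 48% (42% to 54%) for epsilon and 34% (28% to 40%) for gamma, each lower than my bound from above, on the ground “Forty percent conversion leaves about 45 right-handed”. The flask gives 21.1% for epsilon and 30.5% for gamma, so gamma wins.

    free catalyst + left-handed substrate ⇌ catalyst intermediate A (K = 230 M⁻¹, k = 447 M⁻¹ h⁻¹)
    free catalyst + right-handed substrate ⇌ catalyst intermediate B (K = 6.92 M⁻¹, k = 1770 M⁻¹ h⁻¹)
    reagent + catalyst intermediate A → free catalyst + left-handed product (k = 114 M⁻¹ h⁻¹)
    reagent + catalyst intermediate B → free catalyst + right-handed product (k = 45.6 M⁻¹ h⁻¹)
    left-handed substrate ⇌ right-handed substrate (k = 0.0117 h⁻¹)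
    reagent + free catalyst → spent catalyst (k = 0.0580 M⁻¹ h⁻¹)

Reagent left at the end stands at 0.51% in epsilon and 30% in gamma, against my 0.890% and 32.2%. The neighbour flask is epsilon with 4.0 × 10⁻⁴ M of free catalyst. The same scaling makes its reagent half-life 22.0 h, so I reckon that after 2.5 d 15.1% of the reagent stays and 33.9% of the pair has become product. That flask holds 12.6% of its reagent, 33.7% of left-handed product and 1.24% of right-handed product at the end, with an excess of right-handed over left-handed substrate of 21.7%.

The data were computed for an exercise; scatter was added.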